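The 8,8''-biaryl bond is never made by coupling; instead ring A of the luteolin half is grown on C8 of an intact apigenin trimethyl ether. That ring is a phloroglucinol pattern (oxygens on C5'', C7'' and C8a'', aryl on C8''), exactly what a 4-aryl-3-alkoxycyclobutenone and an alkoxyalkyne assemble. One thermal operation on the racemic 3-ethoxy-4-(flavon-8-yl)cyclobutenone with ethoxyacetylene forms C4a''–C8a'' and C5''–C6'', closes the benzene ring, and leaves a single free phenol at C8a'' next to the biaryl bond. That phenol then directs acetylation to C4a'', and chalcone formation, oxidative cyclization and global dealkylation finish the luteolin half.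

Key step: step 5

Assumption (remark on the chemistry): the 8,8''-axis carries four ortho substituents and is probably configurationally stable; the target is drawn without an axial descriptor, so every biaryl compound from the key-step product onward is planned as the racemate.

Locants: unprimed and single-primed numbers belong to the apigenin unit, double- and triple-primed numbers to the luteolin unit. "5,7,4'-Trimethoxyflavon-8-yl" means 5,7-dimethoxy-2-(4-methoxyphenyl)-4-oxo-4H-chromen-8-yl.

Step 1
Reactants: 1 5,7,4'-trimethoxyflavone [5,7-dimethoxy-2-(4-methoxyphenyl)-4H-chromen-4-one]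
Product: 2 8-iodo-5,7,4'-trimethoxyflavone
Conditions: NIS (1.05 equiv), TFA (0.3 equiv), CH3CN, 0 °C to rt, dark
Reagents that add atoms: N-iodosuccinimide, O=C1CCC(=O)N1I
Why: Electrophilic aromatic iodination: with the 5-oxygen methylated there is no chelated 5-hydroxyl to steer attack to C6, so C8 (ortho to O1 and the 7-methoxy, para to the 5-methoxy, less crowded than C6 between two methoxy groups) should be the site, and one equivalent of reagent limits double iodination.

Step 2
Reactants: 2 8-iodo-5,7,4'-trimethoxyflavone; 3 tert-butyl bromoacetate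
Product: 5 tert-butyl (5,7,4'-trimethoxyflavon-8-yl)acetate, via Reformatsky reagent 4 (not isolated)
Conditions: 3, Zn dust (TMSCl-activated), THF, 40 °C; then 2, Pd2(dba)3 (2.5 mol %), XPhos (10 mol %), THF, 65 °C
Reagents that add atoms: none
Why: Negishi cross-coupling of a Reformatsky reagent (palladium-catalysed α-arylation of an ester zinc enolate): the bulky biarylphosphine should carry the di-ortho-substituted aryl iodide through oxidative addition and reductive elimination, and the mild zinc enolate does not add to the vinylogous-ester carbonyl of the flavone.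

Step 3
Reactants: 5 tert-butyl (5,7,4'-trimethoxyflavon-8-yl)acetate
Product: 6 (5,7,4'-trimethoxyflavon-8-yl)acetic acid
Conditions: TFA–CH2Cl2 (1:3), rt
Reagents that add atoms: none
Why: Acidolysis of a tert-butyl ester with loss of isobutene, which frees the acid without the aqueous base that could open the pyranone ring.

Step 4
Reactants: 6 (5,7,4'-trimethoxyflavon-8-yl)acetic acid; 7 ethoxyacetylene
Product: 10 (±)-3-ethoxy-4-(5,7,4'-trimethoxyflavon-8-yl)cyclobut-2-en-1-one, via acid chloride 8 (not isolated), via arylketene 9 (not isolated)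
Conditions: (COCl)2 (1.2 equiv), DMF (cat.), CH2Cl2, 0 °C to rt, evaporate; then 7 (5 equiv), Et3N (1.3 equiv, slow addition), CH2Cl2, 0 °C to rt
Reagents that add atoms: none
Why: Ketene–ynol ether [2+2] cycloaddition: dehydrochlorination of 8 gives arylketene 9, whose carbonyl carbon bonds to the nucleophilic terminal carbon of the excess alkyne and whose α-carbon bonds to the ethoxy-bearing carbon, giving the 3-ethoxy-4-aryl enone; the C4 stereocentre forms without control (racemate) and is erased in step 5, and the low temperature keeps the four-membered ring closed.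

Step 5
Reactants: 10 (±)-3-ethoxy-4-(5,7,4'-trimethoxyflavon-8-yl)cyclobut-2-en-1-one; 7 ethoxyacetylene
Product: 15 8-(2,4-diethoxy-6-hydroxyphenyl)-5,7,4'-trimethoxyflavone, via vinylketene 11 (not isolated), via vinylcyclobutenone 12 (not isolated), via dienylketene 13 (not isolated), via cyclohexadienone 14 (not isolated)
Conditions: 7 (4 equiv), toluene, sealed tube, 80 °C then 110 °C
Reagents that add atoms: none
Why: Danheiser benzannulation: heat opens 10 by conrotatory 4π electrocyclic cleavage of the C8a''–C8'' bond to vinylketene 11, whose ketene carbon (future C8a'') bonds to the unsubstituted alkyne carbon (future C4a'') while its α-carbon (future C6'') bonds to the ethoxy-bearing carbon (future C5'') in a [2+2] cycloaddition that gives 12. A second 4π opening of 12 gives dienylketene 13, and thermal disrotatory 6π electrocyclization re-forms C8a''–C8'' and closes the six-membered ring A as dienone 14, which enolizes to phenol 15 with every atom of both reactants retained. The closest known reaction type is the thermal benzannulation of cyclobutenones with alkoxyacetylenes to monoprotected resorcinols. No stereocentre survives, since the sp3 centres of 10, 12 and 14 vanish on aromatization and the new hindered biaryl axis forms as a racemate without control. The step needs a regioselective ketene–alkyne union, which the polarity match (electrophilic ketene carbon, nucleophilic β-carbon of the ynol ether) secures, so both ethoxy groups end meta and the flavonyl group ortho to the new hydroxyl. Diversion of 11 into a fused naphthol-type ring is shut off because both positions ortho to C8 of the flavone (C7 and C8a) are substituted, and the neutral conditions leave the pyranone and the methyl ethers untouched.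

Step 6
Reactants: 15 8-(2,4-diethoxy-6-hydroxyphenyl)-5,7,4'-trimethoxyflavone
Product: 18 8-(3-acetyl-4,6-diethoxy-2-hydroxyphenyl)-5,7,4'-trimethoxyflavone, via aryl acetate 16 (not isolated), via difluoroboron chelate 17 (not isolated)
Conditions: Ac2O (3 equiv), BF3·OEt2 (6 equiv), 70 °C; then H2O–MeOH, reflux
Reagents that add atoms: acetic anhydride, CC(=O)OC(C)=O
Why: BF3-promoted O-acetylation and Fries rearrangement (Friedel–Crafts ortho-acylation): the acetyl group moves to the only free carbon ortho to the phenol (C4a''), the six-membered difluoroboron chelate 17 makes that isomer the thermodynamic sink over attack at C6'' between the two ethoxy groups, and the apigenin ring A is deactivated by its BF3-bound carbonyl.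

Step 7
Reactants: 18 8-(3-acetyl-4,6-diethoxy-2-hydroxyphenyl)-5,7,4'-trimethoxyflavone; 19 3,4-dimethoxybenzaldehyde
Product: 20 8-{3-[(E)-3-(3,4-dimethoxyphenyl)prop-2-enoyl]-4,6-diethoxy-2-hydroxyphenyl}-5,7,4'-trimethoxyflavone
Conditions: KOH (50% aq), EtOH, rt
Reagents that add atoms: none
Why: Claisen–Schmidt condensation: the methyl ketone enolate adds to the non-enolizable aldehyde and E1cB dehydration gives the thermodynamically favoured (E)-enone, while the apigenin pyranone, which has no acidic α-hydrogen, should tolerate ethanolic hydroxide at room temperature.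

Step 8
Reactants: 20 the (E)-2'-hydroxychalcone of step 7
Product: 21 5'',7''-diethoxy-5,7,4',3''',4'''-pentamethoxy-8,8''-biflavone
Conditions: I2 (10 mol %), DMSO, 130 °C
Reagents that add atoms: none
Why: Iodine-catalysed oxidative cyclization of a 2'-hydroxychalcone: the C8a'' hydroxyl adds to the enone in a 6-endo-trig oxa-Michael sense and the new ring is dehydrogenated by iodination and loss of HI, with DMSO regenerating iodine, a standard flavone closure that aryl ethers survive.

Step 9
Reactants: 21 5'',7''-diethoxy-5,7,4',3''',4'''-pentamethoxy-8,8''-biflavone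
Product: 22 5,7,4',5'',7'',3''',4'''-heptahydroxy-8,8''-biflavone (apigenin-(8→8'')-luteolin, the target)
Conditions: BBr3 (20 equiv), CH2Cl2, −78 °C to 40 °C; then MeOH, H2O
Reagents that add atoms: none
Why: BBr3 ether cleavage: each aryl alkyl ether is activated as its boron adduct and loses the alkyl group to bromide by SN2 (the chelated peri 5- and 5''-groups fastest, the 7-methoxy and the ethoxy groups last, hence excess reagent and warming), hydrolysis of the aryl borates frees all seven hydroxyls, and the two pyranones and the biaryl bond are inert to the reagent.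

Compound list
1 | 5,7,4'-trimethoxyflavone [5,7-dimethoxy-2-(4-methoxyphenyl)-4H-chromen-4-one] | O=c1cc(-c2ccc(OC)cc2)oc2cc(OC)cc(OC)c12 | starting material
2 | 8-iodo-5,7,4'-trimethoxyflavone | Ic1c(OC)cc(OC)c2c(=O)cc(-c3ccc(OC)cc3)oc12 | intermediate
3 | tert-butyl bromoacetate | CC(C)(C)OC(=O)CBr | starting material
4 | (2-tert-butoxy-2-oxoethyl)zinc bromide (Reformatsky reagent) | CC(C)(C)OC(=O)C[Zn]Br | intermediate
5 | tert-butyl 2-[5,7-dimethoxy-2-(4-methoxyphenyl)-4-oxo-4H-chromen-8-yl]acetate | CC(C)(C)OC(=O)Cc1c(OC)cc(OC)c2c(=O)cc(-c3ccc(OC)cc3)oc12 | intermediate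
6 | 2-[5,7-dimethoxy-2-(4-methoxyphenyl)-4-oxo-4H-chromen-8-yl]acetic acid | OC(=O)Cc1c(OC)cc(OC)c2c(=O)cc(-c3ccc(OC)cc3)oc12 | intermediate
7 | ethoxyacetylene (ethoxyethyne) | CCOC#C | starting material
8 | 2-[5,7-dimethoxy-2-(4-methoxyphenyl)-4-oxo-4H-chromen-8-yl]acetyl chloride | ClC(=O)Cc1c(OC)cc(OC)c2c(=O)cc(-c3ccc(OC)cc3)oc12 | intermediate
9 | (5,7,4'-trimethoxyflavon-8-yl)ketene [2-(flavon-8-yl)ethen-1-one] | O=C=Cc1c(OC)cc(OC)c2c(=O)cc(-c3ccc(OC)cc3)oc12 | intermediate
10 | (±)-3-ethoxy-4-(5,7,4'-trimethoxyflavon-8-yl)cyclobut-2-en-1-one | CCOC1=CC(=O)C1c1c(OC)cc(OC)c2c(=O)cc(-c3ccc(OC)cc3)oc12 | intermediate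
11 | (Z)-3-ethoxy-4-(5,7,4'-trimethoxyflavon-8-yl)buta-1,3-dien-1-one (vinylketene, aryl turned outward) | O=C=C/C(OCC)=C/c1c(OC)cc(OC)c2c(=O)cc(-c3ccc(OC)cc3)oc12 | intermediate
12 | (±)-3-ethoxy-4-[(Z)-1-ethoxy-2-(5,7,4'-trimethoxyflavon-8-yl)ethenyl]cyclobut-2-en-1-one | O=C1C=C(OCC)C1/C(OCC)=C/c1c(OC)cc(OC)c2c(=O)cc(-c3ccc(OC)cc3)oc12 | intermediate
13 | (3E,5Z)-3,5-diethoxy-6-(5,7,4'-trimethoxyflavon-8-yl)hexa-1,3,5-trien-1-one (dienylketene, chain ends cis on the central double bond) | O=C=C/C(OCC)=C\C(OCC)=C\c1c(OC)cc(OC)c2c(=O)cc(-c3ccc(OC)cc3)oc12 | intermediate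
14 | (±)-3,5-diethoxy-6-(5,7,4'-trimethoxyflavon-8-yl)cyclohexa-2,4-dien-1-one | O=C1C=C(OCC)C=C(OCC)C1c1c(OC)cc(OC)c2c(=O)cc(-c3ccc(OC)cc3)oc12 | intermediate
15 | 8-(2,4-diethoxy-6-hydroxyphenyl)-5,7-dimethoxy-2-(4-methoxyphenyl)-4H-chromen-4-one | CCOc1cc(OCC)c(-c2c(OC)cc(OC)c3c(=O)cc(-c4ccc(OC)cc4)oc23)c(O)c1 | intermediate
16 | 3,5-diethoxy-2-(5,7,4'-trimethoxyflavon-8-yl)phenyl acetate | CCOc1cc(OCC)c(-c2c(OC)cc(OC)c3c(=O)cc(-c4ccc(OC)cc4)oc23)c(OC(C)=O)c1 | intermediate
17 | difluoroboron chelate of 18 (O–BF2–O bridge between the C8a'' oxygen and the acetyl oxygen) | CCOc1cc(OCC)c(-c2c(OC)cc(OC)c3c(=O)cc(-c4ccc(OC)cc4)oc23)c2O[B-](F)(F)[O+]=C(C)c12 | intermediate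
18 | 8-(3-acetyl-4,6-diethoxy-2-hydroxyphenyl)-5,7-dimethoxy-2-(4-methoxyphenyl)-4H-chromen-4-one | CCOc1cc(OCC)c(-c2c(OC)cc(OC)c3c(=O)cc(-c4ccc(OC)cc4)oc23)c(O)c1C(C)=O | intermediate
19 | 3,4-dimethoxybenzaldehyde | COc1ccc(C=O)cc1OC | starting material
20 | 8-{3-[(E)-3-(3,4-dimethoxyphenyl)prop-2-enoyl]-4,6-diethoxy-2-hydroxyphenyl}-5,7-dimethoxy-2-(4-methoxyphenyl)-4H-chromen-4-one | CCOc1cc(OCC)c(-c2c(OC)cc(OC)c3c(=O)cc(-c4ccc(OC)cc4)oc23)c(O)c1C(=O)/C=C/c1ccc(OC)c(OC)c1 | intermediate
21 | 2-(3,4-dimethoxyphenyl)-5,7-diethoxy-8-[5,7-dimethoxy-2-(4-methoxyphenyl)-4-oxo-4H-chromen-8-yl]-4H-chromen-4-one | CCOc1cc(OCC)c(-c2c(OC)cc(OC)c3c(=O)cc(-c4ccc(OC)cc4)oc23)c2oc(-c3ccc(OC)c(OC)c3)cc(=O)c12 | intermediate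
22 | 8-[2-(3,4-dihydroxyphenyl)-5,7-dihydroxy-4-oxo-4H-chromen-8-yl]-5,7-dihydroxy-2-(4-hydroxyphenyl)-4H-chromen-4-one | O=c1cc(-c2ccc(O)cc2)oc2c(-c3c(O)cc(O)c4c(=O)cc(-c5ccc(O)c(O)c5)oc34)c(O)cc(O)c12 | target

Total step count: 9. Longest linear sequence: 9 steps (1 to 22).

Steps most likely to fail

Step 5. The electron-rich vinylketene released from 10 may be lost to dimerization or to acylation of the phenol already formed before the alkyne intercepts it, or the last 6π closure may be slowed by the bulky C8 substituent. The fallback makes the biaryl bond by known cross-coupling; it sets out from iodide 2 and comes back at acetophenone 18. Miyaura borylation of 2 (B2pin2, PdCl2(dppf), KOAc, dioxane, 90 °C) should give 5,7,4'-trimethoxyflavone-8-boronic acid pinacol ester F1. In parallel, commercial 2',4',6'-trihydroxyacetophenone would be ethylated at its two non-chelated hydroxyls (EtI, K2CO3, acetone, reflux) to 1-(2,4-diethoxy-6-hydroxyphenyl)ethanone F2. Iodination ortho to the hydroxyl (NIS, TFA, CH3CN) would then give 1-(4,6-diethoxy-2-hydroxy-3-iodophenyl)ethanone F3. Suzuki–Miyaura coupling of F1 with F3 (Pd(OAc)2, SPhos, K3PO4, toluene–H2O, 100 °C) would form the tetra-ortho-substituted biaryl and give 18, after which steps 7 to 9 follow unchanged.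

Step 4. The arylketene may dimerize or be consumed by amine-derived nucleophiles faster than it adds the alkyne, or the strained enone may degrade under the amine base before isolation. The fallback generates the same ketene without base or chloride; it sets out from iodide 2 and comes back at phenol 15. Stille coupling of 2 with tributyl(ethoxyethynyl)stannane (PdCl2(PPh3)2, Et4NCl, DMF, 40 °C) should give 8-(ethoxyethynyl)-5,7-dimethoxy-2-(4-methoxyphenyl)-4H-chromen-4-one F4. Heating F4 with a large excess of 7 in toluene at 110–120 °C (sealed tube) should expel ethene by a retro-ene reaction and release ketene 9. Trapping of 9 by 7 gives 10, which at this temperature runs on through the cascade of step 5 to 15; the excess of 7 compensates for its own slow thermolysis.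

Step 6. The acetyl group may be delivered to C6'' between the two ethoxy groups instead of C4a'', or the Lewis acid may strip the peri 5-methoxy group during the rearrangement. The fallback installs the carbonyl carbon by a reaction that can only reach the position ortho to the hydroxyl; it sets out from phenol 15 and comes back at acetophenone 18. Magnesium-phenoxide-directed formylation (MgCl2, Et3N, paraformaldehyde, CH3CN, reflux) should give 8-(4,6-diethoxy-3-formyl-2-hydroxyphenyl)-5,7-dimethoxy-2-(4-methoxyphenyl)-4H-chromen-4-one F5. Addition of MeMgBr (2.2 equiv, THF, −78 °C), where the aldehyde should far outpace the vinylogous-ester carbonyl of the flavone, would give 8-[4,6-diethoxy-2-hydroxy-3-(1-hydroxyethyl)phenyl]-5,7-dimethoxy-2-(4-methoxyphenyl)-4H-chromen-4-one F6 (racemic at the carbinol carbon). Oxidation of the benzylic alcohol with MnO2 (CH2Cl2, rt) would give 18.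

Further compounds
F1 | step 5 | 5,7,4'-trimethoxyflavone-8-boronic acid pinacol ester | CC1(C)OB(OC1(C)C)c1c(OC)cc(OC)c2c(=O)cc(-c3ccc(OC)cc3)oc12
F2 | step 5 | 1-(2,4-diethoxy-6-hydroxyphenyl)ethanone | CCOc1cc(O)c(C(C)=O)c(OCC)c1
F3 | step 5 | 1-(4,6-diethoxy-2-hydroxy-3-iodophenyl)ethanone | CCOc1cc(OCC)c(I)c(O)c1C(C)=O
F4 | step 4 | 8-(ethoxyethynyl)-5,7-dimethoxy-2-(4-methoxyphenyl)-4H-chromen-4-one | CCOC#Cc1c(OC)cc(OC)c2c(=O)cc(-c3ccc(OC)cc3)oc12
F5 | step 6 | 8-(4,6-diethoxy-3-formyl-2-hydroxyphenyl)-5,7-dimethoxy-2-(4-methoxyphenyl)-4H-chromen-4-one | CCOc1cc(OCC)c(-c2c(OC)cc(OC)c3c(=O)cc(-c4ccc(OC)cc4)oc23)c(O)c1C=O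
F6 | step 6 | 8-[4,6-diethoxy-2-hydroxy-3-(1-hydroxyethyl)phenyl]-5,7-dimethoxy-2-(4-methoxyphenyl)-4H-chromen-4-one (racemic carbinol) | CCOc1cc(OCC)c(-c2c(OC)cc(OC)c3c(=O)cc(-c4ccc(OC)cc4)oc23)c(O)c1C(C)O
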